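**Retrosynthetic overview**
1. Target 14 is methyl shikimate with (2E)-3-methylpent-2-enoates on O3 and O5 (ring locants: C1 bears CO2Me, C2 is the vinylic CH, C3–C5 bear oxygen, C6 is CH2). The O3 ester is cut last (acylation of 3,4-diol 12), the O5 ester is installed early by Mitsunobu inversion, and O3/O4 travel as an acetonide (11).
2. The cyclohexene is closed by the C2–C3 bond in a decarboxylative radical ring closure of dioxolane acid 10: the C3 radical attacks C2 of a β-sulfonyl acrylate and sulfinate leaves, restoring C1=C2.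
3. Enabling feature: C3 bears oxygen and is cis to O4, so O3/O4 fit into a 2,2-dimethyl-1,3-dioxolane whose C3 carries CO2H (a tartrate), a source of a nucleophilic dioxolan-4-yl radical. C2 is the β-carbon of the C2=C1–CO2Me enoate and can carry a radical leaving group. The five-membered dioxolane forces the new six-membered ring to fuse cis.
4. Acid 10 comes from L-tartrate acetonide 1 (C3, C4; one CO2Me becomes the C5 aldehyde, the other the radical precursor), methyl 2-(bromomethyl)acrylate 4 (C6, C1, C2, CO2Me) and acid 6, by Barbier allylation, Mitsunobu esterification, ester hydrolysis and iodosulfonylation–dehydroiodination.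
5. Ring order: the 1,3-dioxolane is bought with 1, the cyclohexene is formed in step 7, and the dioxolane is removed in step 8.

Key step: step 7

Assumption: (2E)-3-methylpent-2-enoic acid 6 is taken as a purchasable, geometrically pure building block.

Step 1
Reactants: 1 dimethyl (4R,5R)-2,2-dimethyl-1,3-dioxolane-4,5-dicarboxylate (dimethyl 2,3-O-isopropylidene-L-tartrate)
Product: 2 methyl (4R,5S)-5-(hydroxymethyl)-2,2-dimethyl-1,3-dioxolane-4-carboxylate
Conditions: NaBH4 (0.55 equiv), MeOH, −10 to 0 °C, stopped at partial conversion, 1 recycled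
Reagents that add atoms: none
Why: Controlled hydride reduction of one of two homotopic, α-alkoxy-activated esters of a C2-symmetric diester; either ester gives the same hydroxy ester and no stereocentre is touched.

Step 2
Reactants: 2 methyl (4R,5S)-5-(hydroxymethyl)-2,2-dimethyl-1,3-dioxolane-4-carboxylate
Product: 3 methyl (4R,5R)-5-formyl-2,2-dimethyl-1,3-dioxolane-4-carboxylate
Conditions: Dess–Martin periodinane, CH2Cl2, 0 °C to rt
Reagents that add atoms: none
Why: Dess–Martin oxidation of the primary alcohol under non-basic conditions should give the α-alkoxy aldehyde without epimerisation (the trans dioxolane is also the more stable isomer).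

Step 3
Reactants: 3 methyl (4R,5R)-5-formyl-2,2-dimethyl-1,3-dioxolane-4-carboxylate; 4 methyl 2-(bromomethyl)acrylate
Product: 5 methyl (4R,5S)-5-[(1S)-1-hydroxy-3-(methoxycarbonyl)but-3-en-1-yl]-2,2-dimethyl-1,3-dioxolane-4-carboxylate
Conditions: Zn dust, THF/sat. aq. NH4Cl, 0 °C to rt, neutral work-up
Reagents that add atoms: none
Why: Zinc-mediated Barbier allylation forms the C5–C6 bond; Felkin–Anh attack anti to the dioxolane C–O bond should favour the anti (1S) carbinol, the syn epimer being removed by chromatography, and cold neutral handling avoids lactonisation onto the acrylate ester.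

Step 4
Reactants: 5 methyl (4R,5S)-5-[(1S)-1-hydroxy-3-(methoxycarbonyl)but-3-en-1-yl]-2,2-dimethyl-1,3-dioxolane-4-carboxylate; 6 (2E)-3-methylpent-2-enoic acid
Product: 7 methyl (4R,5S)-5-[(1R)-3-(methoxycarbonyl)-1-{[(2E)-3-methylpent-2-enoyl]oxy}but-3-en-1-yl]-2,2-dimethyl-1,3-dioxolane-4-carboxylate
Conditions: PPh3, DIAD, THF, 0 °C to rt
Reagents that add atoms: none
Why: Mitsunobu esterification (SN2 at the activated carbinol) installs the O5 ester and inverts the carbinol from 1S to 1R, which is the threo C4/C5 relationship of the target; the carboxylate acts only as nucleophile, so the E-enoate is not activated towards isomerisation.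

Step 5
Reactants: 7 methyl (4R,5S)-5-[(1R)-3-(methoxycarbonyl)-1-{[(2E)-3-methylpent-2-enoyl]oxy}but-3-en-1-yl]-2,2-dimethyl-1,3-dioxolane-4-carboxylate
Product: 8 (4R,5S)-5-[(1R)-3-(methoxycarbonyl)-1-{[(2E)-3-methylpent-2-enoyl]oxy}but-3-en-1-yl]-2,2-dimethyl-1,3-dioxolane-4-carboxylic acid
Conditions: LiOH·H2O (1.05 equiv), THF/H2O, 0 °C; then 1 M HCl to pH 3 at 0 °C
Reagents that add atoms: lithium hydroxide, [Li+].[OH-]
Why: Chemoselective saponification: the α-alkoxy dioxolane ester is far more electrophilic than the conjugated, α-branched acrylate ester and the hindered secondary enoate; epimerisation at the dioxolane α-carbon would be harmless because that centre becomes a radical in step 7.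

Step 6
Reactants: 8 (4R,5S)-5-[(1R)-3-(methoxycarbonyl)-1-{[(2E)-3-methylpent-2-enoyl]oxy}but-3-en-1-yl]-2,2-dimethyl-1,3-dioxolane-4-carboxylic acid
Product: 10 (4R,5S)-5-[(1R,3E)-3-(methoxycarbonyl)-1-{[(2E)-3-methylpent-2-enoyl]oxy}-4-(4-methylbenzenesulfonyl)but-3-en-1-yl]-2,2-dimethyl-1,3-dioxolane-4-carboxylic acid, via β-iodo sulfone 9 (not isolated)
Conditions: sodium 4-methylbenzenesulfinate, I2, CH2Cl2/H2O, rt, ambient light; then Et3N (2.1 equiv), CH2Cl2, 0 °C, short contact; 1 M HCl work-up
Reagents that add atoms: sodium 4-methylbenzenesulfinate, Cc1ccc(cc1)S(=O)[O-].[Na+]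
Why: Radical iodosulfonylation (the sulfonyl radical adds to the terminal CH2 of the 1,1-disubstituted acrylate, iodine goes to the tertiary α-ester carbon, and the hindered trisubstituted enoates stay out), then dehydroiodination through the acidic α-sulfonyl hydrogen gives the vinyl sulfone; the E isomer is expected but either geometry serves step 7.

Step 7
Reactants: 10 (4R,5S)-5-[(1R,3E)-3-(methoxycarbonyl)-1-{[(2E)-3-methylpent-2-enoyl]oxy}-4-(4-methylbenzenesulfonyl)but-3-en-1-yl]-2,2-dimethyl-1,3-dioxolane-4-carboxylic acid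
Product: 11 methyl (3aR,7R,7aS)-2,2-dimethyl-7-{[(2E)-3-methylpent-2-enoyl]oxy}-3a,6,7,7a-tetrahydro-1,3-benzodioxole-5-carboxylate (methyl 3,4-O-isopropylidene-5-O-acyl shikimate)
Conditions: Ir[dF(CF3)ppy]2(dtbbpy)PF6 (2 mol%), K2HPO4 (1.1 equiv), degassed DMF (0.005 M), 450 nm LEDs, 25 °C
Reagents that add atoms: none
Why: Proposed new method: the excited trivalent iridium photocatalyst oxidises the carboxylate of 10, loss of CO2 gives the nucleophilic 2,2-dimethyl-1,3-dioxolan-4-yl radical at C3, this adds to C2 (β to the ester, bearing the sulfonyl group) of the tethered acrylate, and the resulting tertiary α-ester radical at C1 expels the 4-methylbenzenesulfonyl radical, which divalent iridium reduces to sulfinate, so the cycle is redox-neutral. The closest known reactions are the intermolecular photoredox decarboxylative vinylation of α-oxy and α-amino acids with vinyl sulfones (radical addition, then β-sulfonyl elimination), the intermolecular couplings of tartrate-acetonide-derived radicals, and 6-endo cyclisations of radicals onto α-tethered acrylates; using them together as a ring-closing decarboxylative alkenylation is the new element. The cyclohexene closes in the 6-endo-trig mode, preferred over 5-exo attack at C1 because C1 is fully substituted, polar matching sends the α-oxy radical to the ester β-carbon, and the 5-exo path would create a quaternary centre and an unstabilised α-sulfonyl radical. The new stereocentre C3 is controlled by the dioxolane ring: the four-atom tether leaves C4 on one face, so bonding can occur only on that face and O3/O4 end up cis whatever the configuration at C3 in 10, while C4 and C5 are untouched. Chemoselectivity rests on the doubly activated sulfonyl acrylate being far more reactive towards a nucleophilic radical than the two β,β-disubstituted enoates and on high dilution against intermolecular addition. Both alkene geometries of 10 and both fates of the C1 radical (β-scission, or reduction to the enolate and loss of sulfinate) converge on 11.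

Step 8
Reactants: 11 methyl (3aR,7R,7aS)-2,2-dimethyl-7-{[(2E)-3-methylpent-2-enoyl]oxy}-3a,6,7,7a-tetrahydro-1,3-benzodioxole-5-carboxylate
Product: 12 methyl (3R,4R,5R)-3,4-dihydroxy-5-{[(2E)-3-methylpent-2-enoyl]oxy}cyclohex-1-ene-1-carboxylate (methyl 5-O-acyl shikimate)
Conditions: CF3CO2H/H2O (4:1), CH2Cl2, 0 °C to rt
Reagents that add atoms: none
Why: Acid-catalysed acetal hydrolysis of the cis-fused isopropylidene acetal; the electron-poor allylic system resists ionisation and the three esters should survive cold aqueous acid.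

Step 9
Reactants: 6 (2E)-3-methylpent-2-enoic acid
Product: 13 (2E)-3-methylpent-2-enoyl chloride
Conditions: (COCl)2, DMF (cat.), CH2Cl2, 0 °C; volatiles removed, used crude
Reagents that add atoms: oxalyl chloride, ClC(=O)C(=O)Cl
Why: Acid chloride formation through the Vilsmeier-type chloroiminium under cold, base-free conditions that should keep the E-trisubstituted alkene intact.

Step 10
Reactants: 12 methyl (3R,4R,5R)-3,4-dihydroxy-5-{[(2E)-3-methylpent-2-enoyl]oxy}cyclohex-1-ene-1-carboxylate; 13 (2E)-3-methylpent-2-enoyl chloride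
Product: 14 methyl (3R,4S,5R)-4-hydroxy-3,5-bis{[(2E)-3-methylpent-2-enoyl]oxy}cyclohex-1-ene-1-carboxylate (target)
Conditions: 13 (1.05 equiv), pyridine, CH2Cl2, −40 to −15 °C
Reagents that add atoms: none
Why: Kinetically controlled O-acylation (nucleophilic acyl substitution): the allylic O3–H is expected to react before O4–H, which is flanked by two oxygenated carbons, in line with the tendency of shikimate esters to react at O3 and O5 before O4; weak base and low temperature suppress vinylketene formation and acyl migration.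

**Compound list**
1 | dimethyl (4R,5R)-2,2-dimethyl-1,3-dioxolane-4,5-dicarboxylate | COC(=O)[C@@H]1OC(C)(C)O[C@H]1C(=O)OC | starting material
2 | methyl (4R,5S)-5-(hydroxymethyl)-2,2-dimethyl-1,3-dioxolane-4-carboxylate | COC(=O)[C@@H]1OC(C)(C)O[C@H]1CO | intermediate
3 | methyl (4R,5R)-5-formyl-2,2-dimethyl-1,3-dioxolane-4-carboxylate | COC(=O)[C@@H]1OC(C)(C)O[C@H]1C=O | intermediate
4 | methyl 2-(bromomethyl)acrylate | COC(=O)C(=C)CBr | starting material
5 | methyl (4R,5S)-5-[(1S)-1-hydroxy-3-(methoxycarbonyl)but-3-en-1-yl]-2,2-dimethyl-1,3-dioxolane-4-carboxylate | COC(=O)[C@@H]1OC(C)(C)O[C@H]1[C@@H](O)CC(=C)C(=O)OC | intermediate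
6 | (2E)-3-methylpent-2-enoic acid | CC/C(C)=C/C(=O)O | starting material
7 | methyl (4R,5S)-5-[(1R)-3-(methoxycarbonyl)-1-{[(2E)-3-methylpent-2-enoyl]oxy}but-3-en-1-yl]-2,2-dimethyl-1,3-dioxolane-4-carboxylate | COC(=O)[C@@H]1OC(C)(C)O[C@H]1[C@H](OC(=O)/C=C(\C)CC)CC(=C)C(=O)OC | intermediate
8 | (4R,5S)-5-[(1R)-3-(methoxycarbonyl)-1-{[(2E)-3-methylpent-2-enoyl]oxy}but-3-en-1-yl]-2,2-dimethyl-1,3-dioxolane-4-carboxylic acid | OC(=O)[C@@H]1OC(C)(C)O[C@H]1[C@H](OC(=O)/C=C(\C)CC)CC(=C)C(=O)OC | intermediate
9 | (4R,5S)-5-[(1R)-3-iodo-3-(methoxycarbonyl)-1-{[(2E)-3-methylpent-2-enoyl]oxy}-4-(4-methylbenzenesulfonyl)butyl]-2,2-dimethyl-1,3-dioxolane-4-carboxylic acid (β-iodo sulfone, both epimers at the iodinated carbon, formed in the flask in step 6) | OC(=O)[C@@H]1OC(C)(C)O[C@H]1[C@H](OC(=O)/C=C(\C)CC)CC(I)(CS(=O)(=O)c2ccc(C)cc2)C(=O)OC | intermediate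
10 | (4R,5S)-5-[(1R,3E)-3-(methoxycarbonyl)-1-{[(2E)-3-methylpent-2-enoyl]oxy}-4-(4-methylbenzenesulfonyl)but-3-en-1-yl]-2,2-dimethyl-1,3-dioxolane-4-carboxylic acid | OC(=O)[C@@H]1OC(C)(C)O[C@H]1[C@H](OC(=O)/C=C(\C)CC)C/C(C(=O)OC)=C\S(=O)(=O)c2ccc(C)cc2 | intermediate
11 | methyl (3aR,7R,7aS)-2,2-dimethyl-7-{[(2E)-3-methylpent-2-enoyl]oxy}-3a,6,7,7a-tetrahydro-1,3-benzodioxole-5-carboxylate | CC1(C)O[C@@H]2C=C(C(=O)OC)C[C@@H](OC(=O)/C=C(\C)CC)[C@@H]2O1 | intermediate
12 | methyl (3R,4R,5R)-3,4-dihydroxy-5-{[(2E)-3-methylpent-2-enoyl]oxy}cyclohex-1-ene-1-carboxylate (C4 is spatially as in 14; the descriptor changes by the priority rules) | O[C@@H]1C=C(C(=O)OC)C[C@@H](OC(=O)/C=C(\C)CC)[C@@H]1O | intermediate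
13 | (2E)-3-methylpent-2-enoyl chloride | CC/C(C)=C/C(=O)Cl | intermediate
14 | methyl (3R,4S,5R)-4-hydroxy-3,5-bis{[(2E)-3-methylpent-2-enoyl]oxy}cyclohex-1-ene-1-carboxylate | CC/C(C)=C/C(=O)O[C@@H]1C=C(C(=O)OC)C[C@@H](OC(=O)/C=C(\C)CC)[C@@H]1O | target

**Step count**
Total steps: 10. Longest linear sequence: 9 (steps 1–8 and 10; step 9 is a one-step side branch).

**Steps most likely to fail**

Step 7 (proposed new method). What may go wrong: hydrogen-atom capture or reduction of the C3 radical before ring closure (protodecarboxylation), intermolecular addition, base-promoted migration of the double bond of 10 out of conjugation with the sulfone, and geometric erosion of the enoates through reversible sulfonyl-radical addition. Fallback (known chemistry, ring closed instead by metathesis at C1=C2): it sets out from 4 and 6 and comes back at 11. Commercial methyl 2,3-O-isopropylidene-β-D-ribofuranoside is iodinated (I2, PPh3, imidazole) to methyl 5-deoxy-5-iodo-2,3-O-isopropylidene-β-D-ribofuranoside F1. Zinc dust in THF/H2O with sonication triggers Bernet–Vasella fragmentation to (4R,5R)-2,2-dimethyl-5-vinyl-1,3-dioxolane-4-carbaldehyde F2. F2 is allylated in the same flask by 4 and zinc to the anti alcohol methyl (4S)-4-[(4S,5R)-2,2-dimethyl-5-vinyl-1,3-dioxolan-4-yl]-4-hydroxy-2-methylidenebutanoate F3. Mitsunobu esterification with 6 (PPh3, DIAD) inverts the carbinol and gives methyl (4R)-4-[(4S,5R)-2,2-dimethyl-5-vinyl-1,3-dioxolan-4-yl]-2-methylidene-4-{[(2E)-3-methylpent-2-enoyl]oxy}butanoate F4. Ring-closing metathesis with the second-generation Grubbs catalyst in refluxing CH2Cl2 then gives 11; here ribose supplies the cis C3/C4 diol directly.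

Step 6. What may go wrong: loss of HI towards C6 or base-promoted migration of the double bond to the allyl sulfone, and E1cB loss of the O5 acyloxy group on prolonged contact with base. Fallback (stepwise ionic route with unambiguous regiochemistry): it sets out from 8 and comes back at 10. Conjugate addition of 4-methylbenzenethiol (Et3N) to the acrylate of 8 gives (4R,5S)-5-[(1R)-3-(methoxycarbonyl)-4-[(4-methylphenyl)sulfanyl]-1-{[(2E)-3-methylpent-2-enoyl]oxy}butyl]-2,2-dimethyl-1,3-dioxolane-4-carboxylic acid F5. N-chlorosuccinimide chlorinates the only sp3 carbon next to sulfur to give (4R,5S)-5-[(1R)-4-chloro-3-(methoxycarbonyl)-4-[(4-methylphenyl)sulfanyl]-1-{[(2E)-3-methylpent-2-enoyl]oxy}butyl]-2,2-dimethyl-1,3-dioxolane-4-carboxylic acid F6. F6 loses HCl with Et3N, which can only place the double bond at C1=C2, giving (4R,5S)-5-[(1R,3E)-3-(methoxycarbonyl)-4-[(4-methylphenyl)sulfanyl]-1-{[(2E)-3-methylpent-2-enoyl]oxy}but-3-en-1-yl]-2,2-dimethyl-1,3-dioxolane-4-carboxylic acid F7 (E isomer expected as the major one). Oxidation with mCPBA (2.2 equiv, CH2Cl2, 0 °C to rt) gives 10.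

Step 10. What may go wrong: insufficient kinetic discrimination between O3 and O4, acyl migration between the cis oxygens, and deconjugation of the acyl donor through vinylketene formation. Fallback (O4 is blocked first, so regiochemistry no longer depends on kinetic discrimination in the acylation): it sets out from 12 and comes back at 14. Borinic-acid-catalysed acylation (2-aminoethyl diphenylborinate cat., chloroacetyl chloride, iPr2NEt, MeCN), which on cis-1,2-diols selects the equatorial oxygen, should give methyl (3R,4R,5R)-4-[(chloroacetyl)oxy]-3-hydroxy-5-{[(2E)-3-methylpent-2-enoyl]oxy}cyclohex-1-ene-1-carboxylate F8. Acylation of the remaining O3–H with 13 (pyridine, DMAP cat.) gives methyl (3R,4S,5R)-4-[(chloroacetyl)oxy]-3,5-bis{[(2E)-3-methylpent-2-enoyl]oxy}cyclohex-1-ene-1-carboxylate F9. Thiourea (NaHCO3, EtOH, rt) then removes only the chloroacetate to give 14.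

**Further compounds**
F1 | step 7 | methyl 5-deoxy-5-iodo-2,3-O-isopropylidene-β-D-ribofuranoside | IC[C@H]1O[C@@H](OC)[C@@H]2OC(C)(C)O[C@H]12
F2 | step 7 | (4R,5R)-2,2-dimethyl-5-vinyl-1,3-dioxolane-4-carbaldehyde | C=C[C@H]1OC(C)(C)O[C@H]1C=O
F3 | step 7 | methyl (4S)-4-[(4S,5R)-2,2-dimethyl-5-vinyl-1,3-dioxolan-4-yl]-4-hydroxy-2-methylidenebutanoate | C=C[C@H]1OC(C)(C)O[C@H]1[C@@H](O)CC(=C)C(=O)OC
F4 | step 7 | methyl (4R)-4-[(4S,5R)-2,2-dimethyl-5-vinyl-1,3-dioxolan-4-yl]-2-methylidene-4-{[(2E)-3-methylpent-2-enoyl]oxy}butanoate | C=C[C@H]1OC(C)(C)O[C@H]1[C@H](OC(=O)/C=C(\C)CC)CC(=C)C(=O)OC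
F5 | step 6 | (4R,5S)-5-[(1R)-3-(methoxycarbonyl)-4-[(4-methylphenyl)sulfanyl]-1-{[(2E)-3-methylpent-2-enoyl]oxy}butyl]-2,2-dimethyl-1,3-dioxolane-4-carboxylic acid | OC(=O)[C@@H]1OC(C)(C)O[C@H]1[C@H](OC(=O)/C=C(\C)CC)CC(CSc2ccc(C)cc2)C(=O)OC
F6 | step 6 | (4R,5S)-5-[(1R)-4-chloro-3-(methoxycarbonyl)-4-[(4-methylphenyl)sulfanyl]-1-{[(2E)-3-methylpent-2-enoyl]oxy}butyl]-2,2-dimethyl-1,3-dioxolane-4-carboxylic acid | OC(=O)[C@@H]1OC(C)(C)O[C@H]1[C@H](OC(=O)/C=C(\C)CC)CC(C(Cl)Sc2ccc(C)cc2)C(=O)OC
F7 | step 6 | (4R,5S)-5-[(1R,3E)-3-(methoxycarbonyl)-4-[(4-methylphenyl)sulfanyl]-1-{[(2E)-3-methylpent-2-enoyl]oxy}but-3-en-1-yl]-2,2-dimethyl-1,3-dioxolane-4-carboxylic acid | OC(=O)[C@@H]1OC(C)(C)O[C@H]1[C@H](OC(=O)/C=C(\C)CC)C/C(C(=O)OC)=C\Sc2ccc(C)cc2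
F8 | step 10 | methyl (3R,4R,5R)-4-[(chloroacetyl)oxy]-3-hydroxy-5-{[(2E)-3-methylpent-2-enoyl]oxy}cyclohex-1-ene-1-carboxylate | O[C@@H]1C=C(C(=O)OC)C[C@@H](OC(=O)/C=C(\C)CC)[C@@H]1OC(=O)CCl
F9 | step 10 | methyl (3R,4S,5R)-4-[(chloroacetyl)oxy]-3,5-bis{[(2E)-3-methylpent-2-enoyl]oxy}cyclohex-1-ene-1-carboxylate | CC/C(C)=C/C(=O)O[C@@H]1C=C(C(=O)OC)C[C@@H](OC(=O)/C=C(\C)CC)[C@@H]1OC(=O)CCl
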